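**Plan**

- Retrosynthetic cuts: (a) three aryl benzyl ethers and one silyl ether; (b) the bond between the carbinol carbon and the aryl-bearing carbon of the 1,3-diol arm (anti-allylboration of 4-(benzyloxy)-3-methoxybenzaldehyde, the vinyl group being a masked CH2OH); (c) the lactone C3–CH2 bond (trans-alkylation of a 4-benzyl-γ-butyrolactone with a benzylic bromide); (d) the lactone ring (Stobbe condensation, asymmetric hydrogenation); (e) the C3a–C3 bond of the dihydrobenzofuran (back to a 2-arylchroman-4-one made from a chromone).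
- Forward order: chromone → (R)-flavanone → ring contraction to the trans-2-aryl-2,3-dihydrobenzofuran-3-carboxylate (five-membered ring closed at C3a–C3) → benzylic bromide. Separately, 5-bromovanillin → (S)-4-benzyl lactone → styrene. Lactone alkylation joins the halves; cross-metathesis, allylboration and ozonolysis/reduction build the diol arm; desilylation and hydrogenolysis finish.
- Enabling feature: C3 of the dihydrobenzofuran carries CH2OH, a reduced carboxyl carbon. Read backwards, that carbon is the C4 carbonyl of a chroman-4-one (rings A and C). C3a–C3 forms when ring-A carbon C4a, electron-rich because it is ortho to ring oxygen O1, shifts from C4 (a cation-stabilising dimethyl ketal) to C3 bearing a trivalent-iodine leaving group, contracting ring C from six to five members.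
- Stereochemistry: C2 of the dihydrobenzofuran from catalytic asymmetric conjugate addition to the chromone; C3 by relay from C2 in the ring contraction (trans). Lactone C4 from Rh-catalysed asymmetric hydrogenation; lactone C3 by anti alkylation. The diol pair from the chair transition state of the (E)-allylboronate (anti) under a chiral phosphoric acid (absolute sense).

Key step: step 4

Assumption: the absolute sense of induction of each chiral catalyst or auxiliary named ((S)-t-BuPyOx, (R,R)-Et-DuPHOS, (S)-TRIP; in the fallbacks (S,S)-TsDPEN and the (S)-oxazolidinone) is assigned by analogy with simple model substrates; if a sense proves opposite, the antipode is used.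

Abbreviations in names: BnV = 4-(benzyloxy)-3-methoxyphenyl; DBF = (2R,3S)-2-BnV-3-{[(tert-butyldimethylsilyl)oxy]methyl}-7-methoxy-2,3-dihydrobenzofuran-5-yl; TBS = tert-butyldimethylsilyl.

**Route**

Step 1
Reactants: 1 1-(2-hydroxy-3-methoxyphenyl)ethanone
Product: 2 1-(5-bromo-2-hydroxy-3-methoxyphenyl)ethanone
Conditions: NBS, MeCN, 0 °C to rt
Reagents that add atoms: N-bromosuccinimide O=C1CCC(=O)N1Br
Why: Electrophilic aromatic bromination; the phenol OH directs to its free para position, which is also meta to the acetyl group, and no stereocenter is formed.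

Step 2
Reactants: 2 1-(5-bromo-2-hydroxy-3-methoxyphenyl)ethanone
Product: 4 6-bromo-8-methoxy-4H-chromen-4-one, via enaminone 3 (not isolated)
Conditions: Me2NCH(OMe)2, toluene, 100 °C; then conc. HCl, CH2Cl2, 40 °C
Reagents that add atoms: N,N-dimethylformamide dimethyl acetal COC(OC)N(C)C
Why: Enaminone chromone synthesis: condensation at the acetyl CH3, then acid-induced addition of the phenol to the enaminone and loss of dimethylamine; no stereocenter.

Step 3
Reactants: 4 6-bromo-8-methoxy-4H-chromen-4-one; 5 [4-(benzyloxy)-3-methoxyphenyl]boronic acid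
Product: 6 (R)-2-BnV-6-bromo-8-methoxychroman-4-one
Conditions: Pd(OCOCF3)2 (5 mol%), (S)-t-BuPyOx (6 mol%), NH4PF6 (30 mol%), H2O (5 equiv), ClCH2CH2Cl, 60 °C
Reagents that add atoms: none
Why: Pyridine-oxazoline/divalent-palladium-catalysed asymmetric conjugate addition of an arylboronic acid to a chromone (Hayashi–Miyaura-type 1,4-addition); the ligand-controlled enantioface of aryl–Pd insertion sets C2 as R, and the cycle stays at divalent palladium so the aryl bromide should be left alone.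

Step 4
Reactants: 6 (R)-2-BnV-6-bromo-8-methoxychroman-4-one
Product: 9 methyl (2R,3R)-2-BnV-5-bromo-7-methoxy-2,3-dihydrobenzofuran-3-carboxylate (trans), via enol ether 7 (not isolated), via iodane 8 (not isolated)
Conditions: PhI(OAc)2 (1.5 equiv), conc. H2SO4 (0.5 equiv), HC(OMe)3, 0 °C to rt; aq. NaHCO3 work-up
Reagents that add atoms: trimethyl orthoformate COC(OC)OC; water O
Why: Acid and orthoformate turn the C4 ketone into methyl enol ether 7, whose C3 attacks trivalent iodine from the face opposite the equatorial C2 aryl group and is re-ketalised to iodanyl ketal 8; PhI then leaves as ring-A carbon C4a shifts from C4 to C3, and the dimethoxycarbenium ion left at C4 is hydrolysed to the methyl ester on work-up. The closest known reaction type is the hypervalent-iodine (or thallium trinitrate) oxidative 1,2-aryl-shift ring contraction of flavanones to methyl trans-2-aryl-2,3-dihydrobenzofuran-3-carboxylates. The five-membered ring O1–C2–C3–C3a–C7a is closed by this 1,2-shift through a bridged phenonium-type transition structure (3-exo attack of the ipso carbon on C3), and the six-membered ring C contracts as the old C4–C4a bond breaks. C3 is the only new stereocenter: the iodane sits trans to the C2 aryl group and is displaced with inversion, which should place the ester trans to the aryl group (2R,3R) while C2 is untouched. The step needs ring-A migration to win over migration of the C2 aryl group (isoflavone formation), dehydrogenation to the flavone and 3-methoxylation; the ortho ring oxygen makes C4a an electron-rich migrating carbon, the ketal makes C4 a stabilised cationic terminus, and the equatorial C3–I bond is anti-periplanar only to the C4–C4a ring bond.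

Step 5
Reactants: 9 methyl (2R,3R)-2-BnV-5-bromo-7-methoxy-2,3-dihydrobenzofuran-3-carboxylate
Product: 10 [(2R,3S)-2-BnV-5-bromo-7-methoxy-2,3-dihydrobenzofuran-3-yl]methanol
Conditions: i-Bu2AlH (2.5 equiv), CH2Cl2, −78 to 0 °C; aq. KNaC4H4O6 work-up
Reagents that add atoms: none
Why: Aluminium hydride reduction of the ester to the primary alcohol at low temperature; C2 and C3 are not touched (the C3 descriptor changes by priority only) and the aryl bromide and benzyl ether are inert.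

Step 6
Reactants: 10 [(2R,3S)-2-BnV-5-bromo-7-methoxy-2,3-dihydrobenzofuran-3-yl]methanol
Product: 11 (2R,3S)-2-BnV-5-bromo-3-[(TBS-oxy)methyl]-7-methoxy-2,3-dihydrobenzofuran
Conditions: TBSCl, imidazole, DMF, rt
Reagents that add atoms: tert-butyldimethylsilyl chloride CC(C)(C)[Si](C)(C)Cl
Why: Standard silylation of a primary alcohol so that it survives the organolithium and enolate steps.

Step 7
Reactants: 11 (2R,3S)-2-BnV-5-bromo-3-[(TBS-oxy)methyl]-7-methoxy-2,3-dihydrobenzofuran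
Product: 14 DBF-methanol (the 5-hydroxymethyl compound), via aryllithium 12 (not isolated), via aldehyde 13 (not isolated)
Conditions: n-BuLi (1.1 equiv), THF, −78 °C; DMF, −78 to 0 °C; then MeOH, NaBH4, 0 °C; aq. NH4Cl work-up
Reagents that add atoms: N,N-dimethylformamide CN(C)C=O
Why: Bromine–lithium exchange outruns any deprotonation at −78 °C, the aryllithium is formylated by DMF (Bouveault formylation) and the aldehyde is reduced in the same flask by borohydride.

Step 8
Reactants: 14 DBF-methanol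
Product: 15 DBF-methyl bromide (the 5-bromomethyl compound)
Conditions: CBr4, PPh3, CH2Cl2, 0 °C
Reagents that add atoms: carbon tetrabromide BrC(Br)(Br)Br
Why: Appel bromination of the benzylic alcohol under near-neutral conditions that leave the silyl ether and the benzylic ring ether intact.

Step 9
Reactants: 16 3-bromo-4-hydroxy-5-methoxybenzaldehyde (5-bromovanillin)
Product: 17 4-(benzyloxy)-3-bromo-5-methoxybenzaldehyde
Conditions: BnBr, K2CO3, DMF, rt
Reagents that add atoms: benzyl bromide BrCc1ccccc1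
Why: Williamson etherification of the phenol.

Step 10
Reactants: 17 4-(benzyloxy)-3-bromo-5-methoxybenzaldehyde; 18 dimethyl succinate
Product: 20 (E)-4-[4-(benzyloxy)-3-bromo-5-methoxyphenyl]-3-(methoxycarbonyl)but-3-enoic acid, via paraconate 19 (not isolated)
Conditions: NaOMe, MeOH, reflux; then aq. HCl
Reagents that add atoms: none
Why: Stobbe condensation: the succinate enolate adds to the aldehyde, the aldolate lactonises to paraconate 19 and E1cB opening gives the (E)-itaconate half-ester with the free acid on the CH2 arm.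

Step 11
Reactants: 20 (E)-4-[4-(benzyloxy)-3-bromo-5-methoxyphenyl]-3-(methoxycarbonyl)but-3-enoic acid
Product: 21 (S)-4-[4-(benzyloxy)-3-bromo-5-methoxyphenyl]-3-(methoxycarbonyl)butanoic acid
Conditions: H2 (5 bar), [Rh(cod)((R,R)-Et-DuPHOS)]BF4 (1 mol%), NaOMe (10 mol%), MeOH, rt
Reagents that add atoms: none
Why: Rhodium–bisphosphine asymmetric hydrogenation of a Stobbe itaconate half-ester; chelation of alkene and carboxylate to the cationic rhodium complex fixes the enantioface and sets the new stereocenter as S, and the homogeneous catalyst should not touch the aryl bromide or benzyl ether.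

Step 12
Reactants: 21 (S)-4-[4-(benzyloxy)-3-bromo-5-methoxyphenyl]-3-(methoxycarbonyl)butanoic acid
Product: 23 (S)-4-[4-(benzyloxy)-3-bromo-5-methoxybenzyl]dihydrofuran-2(3H)-one, via hydroxy acid 22 (not isolated)
Conditions: KOH (1 equiv), EtOH; CaCl2, NaBH4, 0 °C to rt; then 2 M HCl, rt
Reagents that add atoms: none
Why: Chemoselective borohydride reduction of the ester beside the carboxylate (calcium borohydride formed in the flask), then acid-induced lactonisation; the stereocenter is not involved.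

Step 13
Reactants: 23 (S)-4-[4-(benzyloxy)-3-bromo-5-methoxybenzyl]dihydrofuran-2(3H)-one
Product: 24 (S)-4-[4-(benzyloxy)-3-methoxy-5-vinylbenzyl]dihydrofuran-2(3H)-one
Conditions: CH2=CHBF3K, PdCl2(dppf)·CH2Cl2 (3 mol%), Et3N, n-PrOH, 90 °C
Reagents that add atoms: potassium vinyltrifluoroborate C=C[B-](F)(F)F.[K+]
Why: Suzuki–Miyaura vinylation of the aryl bromide with a vinyltrifluoroborate; the weak amine base leaves the lactone and its stereocenter untouched.

Step 14
Reactants: 24 (S)-4-[4-(benzyloxy)-3-methoxy-5-vinylbenzyl]dihydrofuran-2(3H)-one; 15 DBF-methyl bromide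
Product: 26 (3S,4S)-4-[4-(benzyloxy)-3-methoxy-5-vinylbenzyl]-3-(DBF-methyl)dihydrofuran-2(3H)-one, via lithium enolate 25 (not isolated)
Conditions: LiN(SiMe3)2 (1.05 equiv), THF, −78 °C; then 15, DMPU, −78 to −30 °C
Reagents that add atoms: none
Why: SN2 alkylation of a 4-substituted γ-butyrolactone lithium enolate; the benzylic bromide enters anti to the C4 benzyl group and sets C3 as S (trans), as in dibenzylbutyrolactone lignan syntheses.

Step 15
Reactants: 26 (3S,4S)-4-[4-(benzyloxy)-3-methoxy-5-vinylbenzyl]-3-(DBF-methyl)dihydrofuran-2(3H)-one; 27 2-allyl-4,4,5,5-tetramethyl-1,3,2-dioxaborolane (3 equiv)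
Product: 28 (3S,4S)-4-{4-(benzyloxy)-3-methoxy-5-[(E)-3-(4,4,5,5-tetramethyl-1,3,2-dioxaborolan-2-yl)prop-1-enyl]benzyl}-3-(DBF-methyl)dihydrofuran-2(3H)-one
Conditions: second-generation Grubbs catalyst RuCl2(=CHPh)(H2IMes)(PCy3) (5 mol%), CH2Cl2, 40 °C
Reagents that add atoms: none
Why: Olefin cross-metathesis of a styrene with allyl pinacol boronate; the (E)-styrenyl alkene is favoured and loss of ethylene drives the reaction.

Step 16
Reactants: 28 the (E)-allylboronate; 29 4-(benzyloxy)-3-methoxybenzaldehyde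
Product: 31 (3S,4S)-4-{4-(benzyloxy)-3-[(1S,2R)-1-BnV-1-hydroxybut-3-en-2-yl]-5-methoxybenzyl}-3-(DBF-methyl)dihydrofuran-2(3H)-one, via borate 30 (not isolated)
Conditions: (S)-TRIP (3,3'-bis(2,4,6-triisopropylphenyl)-1,1'-binaphthyl-2,2'-diyl hydrogen phosphate, 10 mol%), 4 Å molecular sieves, toluene, −30 °C to rt; aq. NaHCO3 work-up
Reagents that add atoms: none
Why: Chiral phosphoric acid-catalysed allylboration of an aldehyde; the closed chair transition state of the (E)-γ-aryl boronate gives the anti relation of C–OH and C–aryl, and the acid, hydrogen-bonded to a boronate oxygen, selects the aldehyde face to set the carbinol carbon as S and its neighbour as R.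

Step 17
Reactants: 31 the homoallylic alcohol
Product: 33 (3S,4S)-4-{4-(benzyloxy)-3-[(1S,2S)-1-BnV-1,3-dihydroxypropan-2-yl]-5-methoxybenzyl}-3-(DBF-methyl)dihydrofuran-2(3H)-one, via aldehyde 32 (not isolated)
Conditions: O3, CH2Cl2/MeOH (4:1), −78 °C (Sudan Red 7B end point); then NaBH4, −78 to 0 °C
Reagents that add atoms: ozone [O-][O+]=O
Why: Ozonolysis of the terminal alkene with borohydride reduction in the same flask, so that the epimerisable α-aryl β-hydroxy aldehyde is reduced as it forms; both stereocenters are retained (the aryl-bearing carbon becomes S by priority change only).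

Step 18
Reactants: 33 the 1,3-diol
Product: 34 (3S,4S)-4-{4-(benzyloxy)-3-[(1S,2S)-1-BnV-1,3-dihydroxypropan-2-yl]-5-methoxybenzyl}-3-{[(2R,3S)-2-BnV-3-(hydroxymethyl)-7-methoxy-2,3-dihydrobenzofuran-5-yl]methyl}dihydrofuran-2(3H)-one
Conditions: HF·pyridine, THF/pyridine, 0 °C to rt
Reagents that add atoms: none
Why: Fluoride cleavage of the primary silyl ether under pyridine-buffered conditions that should neither open the lactone nor ionise the benzylic alcohol.

Step 19
Reactants: 34 the tris(benzyl ether) triol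
Product: 35 CNP0199264.1, (3S,4S)-4-{4-hydroxy-3-[(1S,2S)-1,3-dihydroxy-1-(4-hydroxy-3-methoxyphenyl)propan-2-yl]-5-methoxybenzyl}-3-{[(2R,3S)-2-(4-hydroxy-3-methoxyphenyl)-3-(hydroxymethyl)-7-methoxy-2,3-dihydrobenzofuran-5-yl]methyl}dihydrofuran-2(3H)-one
Conditions: H2 (1 atm), 10% Pd/C, EtOAc/EtOH (1:1), rt
Reagents that add atoms: none
Why: Hydrogenolysis of the three aryl benzyl ethers; under neutral conditions these should cleave much faster than the benzylic C–O bonds of the dihydrobenzofuran and of the secondary alcohol.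

**Compound list**

1 | 1-(2-hydroxy-3-methoxyphenyl)ethanone | CC(=O)c1cccc(OC)c1O | starting material
2 | 1-(5-bromo-2-hydroxy-3-methoxyphenyl)ethanone | CC(=O)c1cc(Br)cc(OC)c1O | intermediate
3 | (E)-1-(5-bromo-2-hydroxy-3-methoxyphenyl)-3-(dimethylamino)prop-2-en-1-one | CN(C)/C=C/C(=O)c1cc(Br)cc(OC)c1O | intermediate
4 | 6-bromo-8-methoxy-4H-chromen-4-one | O=c1ccoc2c(OC)cc(Br)cc12 | intermediate
5 | [4-(benzyloxy)-3-methoxyphenyl]boronic acid | COc1cc(B(O)O)ccc1OCc1ccccc1 | starting material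
6 | (R)-2-[4-(benzyloxy)-3-methoxyphenyl]-6-bromo-8-methoxychroman-4-one | O=C1C[C@H](c2ccc(OCc3ccccc3)c(OC)c2)Oc2c(OC)cc(Br)cc21 | intermediate
7 | (R)-2-[4-(benzyloxy)-3-methoxyphenyl]-6-bromo-4,8-dimethoxy-2H-chromene | COC1=C[C@H](c2ccc(OCc3ccccc3)c(OC)c2)Oc2c(OC)cc(Br)cc21 | intermediate
8 | (2S,3S)-3-[acetoxy(phenyl)-λ3-iodanyl]-2-[4-(benzyloxy)-3-methoxyphenyl]-6-bromo-4,4,8-trimethoxychromane | COC1(OC)[C@@H](I(OC(C)=O)c2ccccc2)[C@H](c2ccc(OCc3ccccc3)c(OC)c2)Oc2c(OC)cc(Br)cc21 | intermediate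
9 | methyl (2R,3R)-2-[4-(benzyloxy)-3-methoxyphenyl]-5-bromo-7-methoxy-2,3-dihydrobenzofuran-3-carboxylate | Brc1cc(OC)c2c(c1)[C@@H](C(=O)OC)[C@H](c1ccc(OCc3ccccc3)c(OC)c1)O2 | intermediate
10 | [(2R,3S)-2-[4-(benzyloxy)-3-methoxyphenyl]-5-bromo-7-methoxy-2,3-dihydrobenzofuran-3-yl]methanol | Brc1cc(OC)c2c(c1)[C@@H](CO)[C@H](c1ccc(OCc3ccccc3)c(OC)c1)O2 | intermediate
11 | tert-butyl{[(2R,3S)-2-[4-(benzyloxy)-3-methoxyphenyl]-5-bromo-7-methoxy-2,3-dihydrobenzofuran-3-yl]methoxy}dimethylsilane | Brc1cc(OC)c2c(c1)[C@@H](CO[Si](C)(C)C(C)(C)C)[C@H](c1ccc(OCc3ccccc3)c(OC)c1)O2 | intermediate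
12 | 5-lithio analogue of 11 (aryllithium) | [Li]c1cc(OC)c2c(c1)[C@@H](CO[Si](C)(C)C(C)(C)C)[C@H](c1ccc(OCc3ccccc3)c(OC)c1)O2 | intermediate
13 | (2R,3S)-2-[4-(benzyloxy)-3-methoxyphenyl]-3-{[(tert-butyldimethylsilyl)oxy]methyl}-7-methoxy-2,3-dihydrobenzofuran-5-carbaldehyde | O=Cc1cc(OC)c2c(c1)[C@@H](CO[Si](C)(C)C(C)(C)C)[C@H](c1ccc(OCc3ccccc3)c(OC)c1)O2 | intermediate
14 | [(2R,3S)-2-[4-(benzyloxy)-3-methoxyphenyl]-3-{[(tert-butyldimethylsilyl)oxy]methyl}-7-methoxy-2,3-dihydrobenzofuran-5-yl]methanol | OCc1cc(OC)c2c(c1)[C@@H](CO[Si](C)(C)C(C)(C)C)[C@H](c1ccc(OCc3ccccc3)c(OC)c1)O2 | intermediate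
15 | {[(2R,3S)-2-[4-(benzyloxy)-3-methoxyphenyl]-5-(bromomethyl)-7-methoxy-2,3-dihydrobenzofuran-3-yl]methoxy}(tert-butyl)dimethylsilane | BrCc1cc(OC)c2c(c1)[C@@H](CO[Si](C)(C)C(C)(C)C)[C@H](c1ccc(OCc3ccccc3)c(OC)c1)O2 | intermediate
16 | 3-bromo-4-hydroxy-5-methoxybenzaldehyde (5-bromovanillin) | COc1cc(C=O)cc(Br)c1O | starting material
17 | 4-(benzyloxy)-3-bromo-5-methoxybenzaldehyde | COc1cc(C=O)cc(Br)c1OCc1ccccc1 | intermediate
18 | dimethyl succinate | COC(=O)CCC(=O)OC | starting material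
19 | methyl 2-[4-(benzyloxy)-3-bromo-5-methoxyphenyl]-5-oxotetrahydrofuran-3-carboxylate (paraconate, diastereomer mixture) | COC(=O)C1CC(=O)OC1c1cc(OC)c(OCc2ccccc2)c(Br)c1 | intermediate
20 | (E)-4-[4-(benzyloxy)-3-bromo-5-methoxyphenyl]-3-(methoxycarbonyl)but-3-enoic acid | COC(=O)/C(CC(=O)O)=C/c1cc(OC)c(OCc2ccccc2)c(Br)c1 | intermediate
21 | (S)-4-[4-(benzyloxy)-3-bromo-5-methoxyphenyl]-3-(methoxycarbonyl)butanoic acid | COC(=O)[C@H](CC(=O)O)Cc1cc(OC)c(OCc2ccccc2)c(Br)c1 | intermediate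
22 | (S)-4-[4-(benzyloxy)-3-bromo-5-methoxyphenyl]-3-(hydroxymethyl)butanoic acid | OC[C@H](CC(=O)O)Cc1cc(OC)c(OCc2ccccc2)c(Br)c1 | intermediate
23 | (S)-4-[4-(benzyloxy)-3-bromo-5-methoxybenzyl]dihydrofuran-2(3H)-one | COc1cc(C[C@@H]2COC(=O)C2)cc(Br)c1OCc1ccccc1 | intermediate
24 | (S)-4-[4-(benzyloxy)-3-methoxy-5-vinylbenzyl]dihydrofuran-2(3H)-one | C=Cc1cc(C[C@@H]2COC(=O)C2)cc(OC)c1OCc1ccccc1 | intermediate
25 | lithium enolate of 24 | C=Cc1cc(C[C@@H]2COC(O[Li])=C2)cc(OC)c1OCc1ccccc1 | intermediate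
26 | (3S,4S)-4-[4-(benzyloxy)-3-methoxy-5-vinylbenzyl]-3-(DBF-methyl)dihydrofuran-2(3H)-one | C=Cc1cc(C[C@@H]2COC(=O)[C@H]2Cc2cc(OC)c3c(c2)[C@@H](CO[Si](C)(C)C(C)(C)C)[C@H](c2ccc(OCc4ccccc4)c(OC)c2)O3)cc(OC)c1OCc1ccccc1 | intermediate
27 | 2-allyl-4,4,5,5-tetramethyl-1,3,2-dioxaborolane | C=CCB1OC(C)(C)C(C)(C)O1 | starting material
28 | (3S,4S)-4-{4-(benzyloxy)-3-methoxy-5-[(E)-3-(4,4,5,5-tetramethyl-1,3,2-dioxaborolan-2-yl)prop-1-enyl]benzyl}-3-(DBF-methyl)dihydrofuran-2(3H)-one | CC1(C)OB(C/C=C/c2cc(C[C@@H]3COC(=O)[C@H]3Cc3cc(OC)c4c(c3)[C@@H](CO[Si](C)(C)C(C)(C)C)[C@H](c3ccc(OCc5ccccc5)c(OC)c3)O4)cc(OC)c2OCc2ccccc2)OC1(C)C | intermediate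
29 | 4-(benzyloxy)-3-methoxybenzaldehyde | COc1cc(C=O)ccc1OCc1ccccc1 | starting material
30 | O-(4,4,5,5-tetramethyl-1,3,2-dioxaborolan-2-yl) ester of 31 | COc1cc([C@@H](OB2OC(C)(C)C(C)(C)O2)[C@H](C=C)c2cc(C[C@@H]3COC(=O)[C@H]3Cc3cc(OC)c4c(c3)[C@@H](CO[Si](C)(C)C(C)(C)C)[C@H](c3ccc(OCc5ccccc5)c(OC)c3)O4)cc(OC)c2OCc2ccccc2)ccc1OCc1ccccc1 | intermediate
31 | (3S,4S)-4-{4-(benzyloxy)-3-[(1S,2R)-1-BnV-1-hydroxybut-3-en-2-yl]-5-methoxybenzyl}-3-(DBF-methyl)dihydrofuran-2(3H)-one | COc1cc([C@@H](O)[C@H](C=C)c2cc(C[C@@H]3COC(=O)[C@H]3Cc3cc(OC)c4c(c3)[C@@H](CO[Si](C)(C)C(C)(C)C)[C@H](c3ccc(OCc5ccccc5)c(OC)c3)O4)cc(OC)c2OCc2ccccc2)ccc1OCc1ccccc1 | intermediate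
32 | (3S,4S)-4-{4-(benzyloxy)-3-[(2R,3S)-3-BnV-3-hydroxy-1-oxopropan-2-yl]-5-methoxybenzyl}-3-(DBF-methyl)dihydrofuran-2(3H)-one | COc1cc([C@@H](O)[C@H](C=O)c2cc(C[C@@H]3COC(=O)[C@H]3Cc3cc(OC)c4c(c3)[C@@H](CO[Si](C)(C)C(C)(C)C)[C@H](c3ccc(OCc5ccccc5)c(OC)c3)O4)cc(OC)c2OCc2ccccc2)ccc1OCc1ccccc1 | intermediate
33 | (3S,4S)-4-{4-(benzyloxy)-3-[(1S,2S)-1-BnV-1,3-dihydroxypropan-2-yl]-5-methoxybenzyl}-3-(DBF-methyl)dihydrofuran-2(3H)-one | COc1cc([C@@H](O)[C@H](CO)c2cc(C[C@@H]3COC(=O)[C@H]3Cc3cc(OC)c4c(c3)[C@@H](CO[Si](C)(C)C(C)(C)C)[C@H](c3ccc(OCc5ccccc5)c(OC)c3)O4)cc(OC)c2OCc2ccccc2)ccc1OCc1ccccc1 | intermediate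
34 | (3S,4S)-4-{4-(benzyloxy)-3-[(1S,2S)-1-BnV-1,3-dihydroxypropan-2-yl]-5-methoxybenzyl}-3-{[(2R,3S)-2-BnV-3-(hydroxymethyl)-7-methoxy-2,3-dihydrobenzofuran-5-yl]methyl}dihydrofuran-2(3H)-one | COc1cc([C@@H](O)[C@H](CO)c2cc(C[C@@H]3COC(=O)[C@H]3Cc3cc(OC)c4c(c3)[C@@H](CO)[C@H](c3ccc(OCc5ccccc5)c(OC)c3)O4)cc(OC)c2OCc2ccccc2)ccc1OCc1ccccc1 | intermediate
35 | CNP0199264.1 | COc1cc([C@@H](O)[C@H](CO)c2cc(C[C@@H]3COC(=O)[C@H]3Cc3cc(OC)c4c(c3)[C@@H](CO)[C@H](c3ccc(O)c(OC)c3)O4)cc(OC)c2O)ccc1O | target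

**Step count and risks**

Total step count: 19. Longest linear sequence: 14 steps (steps 1–8, then 14–19).

Steps most likely to fail:

Step 4. Under the acidic oxidising conditions, migration of the electron-rich C2 aryl group to C3, dehydrogenation to the flavone, or acid-induced opening of ring C with erosion of the C2 configuration may compete with the ring-A shift. The fallback is a photochemical Wolff ring contraction that sets out from 6 and returns at 9. Condensation of 6 with Me2NCH(OMe)2 (toluene, 90 °C) gives the 3-(dimethylaminomethylene) ketone F1. Deformylative diazo transfer with TsN3 (MeCN, rt) gives the 3-diazo ketone F2. Irradiation (365 nm, MeOH) expels nitrogen and the same ring-A carbon migrates to give the ketene F3, which methanol traps as a mixture of 9 and the cis ester F4. Catalytic NaOMe in MeOH equilibrates F4 to the trans ester 9.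

Step 16. Facial control by the phosphoric acid may be weak with a γ-aryl boronate and a slow, electron-rich aldehyde, so that the uncatalysed background reaction gives a mixture of the two anti diastereomers that cannot be separated. The fallback is an auxiliary-controlled anti-aldol that sets out from 26 and returns at 33. Hydroboration–oxidation of the styrene (9-BBN, THF; NaBO3·4H2O) gives the 2-arylethanol F5. Oxidation (TEMPO, PhI(OAc)2, MeCN/H2O) gives the arylacetic acid F6. Acylation of (S)-4-benzyl-2-oxazolidinone (t-BuCOCl, Et3N; LiCl) gives the imide F7. The MgCl2-catalysed anti-aldol with 29 (MgCl2, Et3N, Me3SiCl, EtOAc, rt) gives the silylated anti adduct F8. NaBH4 in THF/H2O followed by dilute citric acid removes the auxiliary and the trimethylsilyl group to give 33.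

Step 3. Insertion may be slow or poorly face-selective with the electron-rich boronic acid, protodeboronation may consume it, and zerovalent palladium formed adventitiously may attack the aryl bromide. The fallback is a resolution route that sets out from 2 (with 29) and returns at 6. Claisen–Schmidt condensation (KOH, EtOH, rt) gives the chalcone F9. Oxa-Michael cyclisation (NaOAc, EtOH, reflux) gives the racemic flavanone F10. Kinetic resolution by asymmetric transfer hydrogenation (RuCl[(S,S)-TsDPEN](p-cymene), HCO2H/Et3N, EtOAc) reduces the (S)-enantiomer to the cis-flavan-4-ol F11 and leaves (R)-flavanone 6, separated by chromatography.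

**Further compounds**

F1 | step 4 | (S,E)-2-BnV-6-bromo-3-[(dimethylamino)methylene]-8-methoxychroman-4-one (C2 geometry as in 6) | O=C1/C(=C/N(C)C)[C@H](c2ccc(OCc3ccccc3)c(OC)c2)Oc2c(OC)cc(Br)cc21
F2 | step 4 | (S)-2-BnV-6-bromo-3-diazo-8-methoxychroman-4-one (C2 geometry as in 6) | O=C1C(=[N+]=[N-])[C@H](c2ccc(OCc3ccccc3)c(OC)c2)Oc2c(OC)cc(Br)cc21
F3 | step 4 | (S)-2-BnV-5-bromo-7-methoxy-3-(oxomethylidene)-2,3-dihydrobenzofuran (ketene; C2 geometry as in 6) | O=C=C1[C@H](c2ccc(OCc3ccccc3)c(OC)c2)Oc2c(OC)cc(Br)cc21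
F4 | step 4 | methyl (2R,3S)-2-BnV-5-bromo-7-methoxy-2,3-dihydrobenzofuran-3-carboxylate (cis) | Brc1cc(OC)c2c(c1)[C@H](C(=O)OC)[C@H](c1ccc(OCc3ccccc3)c(OC)c1)O2
F5 | step 16 | (3S,4S)-4-[4-(benzyloxy)-3-(2-hydroxyethyl)-5-methoxybenzyl]-3-(DBF-methyl)dihydrofuran-2(3H)-one | OCCc1cc(C[C@@H]2COC(=O)[C@H]2Cc2cc(OC)c3c(c2)[C@@H](CO[Si](C)(C)C(C)(C)C)[C@H](c2ccc(OCc4ccccc4)c(OC)c2)O3)cc(OC)c1OCc1ccccc1
F6 | step 16 | 2-[2-(benzyloxy)-3-methoxy-5-{[(3S,4S)-4-(DBF-methyl)-5-oxotetrahydrofuran-3-yl]methyl}phenyl]acetic acid | OC(=O)Cc1cc(C[C@@H]2COC(=O)[C@H]2Cc2cc(OC)c3c(c2)[C@@H](CO[Si](C)(C)C(C)(C)C)[C@H](c2ccc(OCc4ccccc4)c(OC)c2)O3)cc(OC)c1OCc1ccccc1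
F7 | step 16 | (S)-4-benzyl-3-{2-[2-(benzyloxy)-3-methoxy-5-{[(3S,4S)-4-(DBF-methyl)-5-oxotetrahydrofuran-3-yl]methyl}phenyl]acetyl}oxazolidin-2-one | O=C(Cc1cc(C[C@@H]2COC(=O)[C@H]2Cc2cc(OC)c3c(c2)[C@@H](CO[Si](C)(C)C(C)(C)C)[C@H](c2ccc(OCc4ccccc4)c(OC)c2)O3)cc(OC)c1OCc1ccccc1)N1[C@@H](Cc2ccccc2)COC1=O
F8 | step 16 | (S)-4-benzyl-3-{(2R,3S)-3-BnV-2-[2-(benzyloxy)-3-methoxy-5-{[(3S,4S)-4-(DBF-methyl)-5-oxotetrahydrofuran-3-yl]methyl}phenyl]-3-(trimethylsilyloxy)propanoyl}oxazolidin-2-one | COc1cc([C@@H](O[Si](C)(C)C)[C@H](C(=O)N2[C@@H](Cc3ccccc3)COC2=O)c2cc(C[C@@H]3COC(=O)[C@H]3Cc3cc(OC)c4c(c3)[C@@H](CO[Si](C)(C)C(C)(C)C)[C@H](c3ccc(OCc5ccccc5)c(OC)c3)O4)cc(OC)c2OCc2ccccc2)ccc1OCc1ccccc1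
F9 | step 3 | (E)-3-BnV-1-(5-bromo-2-hydroxy-3-methoxyphenyl)prop-2-en-1-one | COc1cc(/C=C/C(=O)c2cc(Br)cc(OC)c2O)ccc1OCc1ccccc1
F10 | step 3 | racemic 2-BnV-6-bromo-8-methoxychroman-4-one | O=C1CC(c2ccc(OCc3ccccc3)c(OC)c2)Oc2c(OC)cc(Br)cc21
F11 | step 3 | (2S,4S)-2-BnV-6-bromo-8-methoxychroman-4-ol (cis) | O[C@H]1C[C@@H](c2ccc(OCc3ccccc3)c(OC)c2)Oc2c(OC)cc(Br)cc21
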